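The readings are simulated for an exercise.

In the early hours of the north-east run target reads 73.6% at 2.50 h, and from 4.00 h on the readings scatter about one level, and that early clock is what you should count with.

| flask | substrate | partner | gas | remark | time |
|---|---|---|---|---|---|
| north-east | 0.24 M | 0.216 M | 66 mM (held) | run made earlier |  |
| east | 0.24 M | 0.30 M | 66 mM (held) | run made earlier |  |
| north | 0.24 M | 0.48 M | 66 mM (held) | run made earlier |  |
| south-east | 0.36 M | 0.216 M | 66 mM (held) | run made earlier |  |
| oak | 0.24 M | 0.216 M (fed, over 25 h) | 66 mM (held) | all else is in the flask from the start; the feed brings no volume worth counting | 30 h |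
| ash | 0.24 M | 0.216 M | 66 mM (held) | everything together at the start | 30 h |
| maple | 0.24 M (fed, over 25 h) | 0.216 M | 66 mM (held) | all else is in the flask from the start; the feed brings no volume worth counting | 30 h |

- north-east (time / h: target / %): 2.50: 73.6; 4.00: 76.5; 6.00: 79.0; 10.0: 76.0; 20.0: 79.0; 30.0: 75.9
- east (time / h: target / %): 5.00: 88.0; 10.0: 88.9; 15.0: 88.8; 20.0: 87.9; 25.0: 88.6; 30.0: 88.6
- north (time / h: target / %): 2.50: 94.6; 4.00: 94.4; 6.00: 97.2; 10.0: 96.3; 20.0: 95.2; 30.0: 95.8
- south-east (time / h: target / %): 6.00: 60.7; 12.0: 59.7; 20.0: 59.5; 25.0: 60.0; 30.0: 61.4

(readings scatter by 1 percentage point)

- what is said of target includes idle adduct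
- at the start none of rival reagent is dissolved
- reactions considered so far: substrate + rival reagent -> side product; gas <-> rival reagent; substrate + partner -> target; partner + target <-> idle adduct

* which flask leads in amount of target, in percent of the substrate charged ("all alike" within 1.5 percentage points) (oak / ash / maple / all alike)
* how much target is there at the end, in percent of the substrate charged: oak
* how much target is there at the end, in percent of the substrate charged: ash
* how much target is there at the end, in percent of the substrate charged: maple

1. The north-east readings level at about 77.3% of the substrate charged, so about 0.0545 M of substrate became side product, while about 0.0305 M of the partner charge did not become target: partner, on paper the limiting reagent, outlasts substrate in the north-east run.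

2. Dividing that side product by the middle of the interval in which the readings reach their level, 3.25 h, gives the rival supply, the concentration of rival reagent that substrate takes up per hour, on average, while substrate lasts, here a rough reading of about 0.0168 M h⁻¹.

3. You now have two ways of reckoning. The first carries the north-east ratio over, giving 77.3% for any flask with these charges, and ash, the same recipe as the north-east run, is where I commit to it. The second counts turnovers per hour: oak's partner feed of 0.00864 M h⁻¹ is slower than the rival supply, so by this count substrate in oak lasts about 9.44 h and target takes about 34.0%.

4. The two part, and I hold the first to be the cheat, because its ratio belongs to a clock of 3.25 h, and oak's clock is longer. In maple the substrate feed of 0.00960 M h⁻¹ is slower than the rival supply, by 0.00720 M h⁻¹, so I expect dissolved rival reagent to build up in maple, and I place maple between 34.0% and 77.3%.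

5. The forecast gave oak 27%, ash 77.5% and, reasoning for maple that “selectivity follows the same integral as batch”, maple 72%, with ash leading.

6. The flasks give oak 29.8%, ash 78.1% and maple 49.7%, with ash leading.

    substrate + rival reagent → side product (k = 33.0 M⁻¹ h⁻¹)
    gas ⇌ rival reagent, rate k2*(csat - [rival reagent]) (kL = 0.280 h⁻¹)
    substrate + partner → target (k = 11.0 M⁻¹ h⁻¹)
    partner + target ⇌ idle adduct, settled at all times (K = 3.10 M⁻¹)

In oak the step to target and the step to side product ran early, with half of their turnover up to the asked time done by 4.85 h and 5.01 h, and substrate was down to 0.00707% at 15.0 h; oak's 29.8% lies 4.2 percentage points under the count made with 0.0168 M h⁻¹. In maple rival reagent stood at 0.0478 M at 15.0 h beside 1.40% of substrate, and the flask ended with 49.7% target and 50.3% side product.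

A neighbour of oak charged with 0.054 M of partner has a feed of 0.00216 M h⁻¹, which against 0.0168 M h⁻¹ counts 11.4% target. The computed flask gives 9.98%.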